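The route rests on reading the spiroketal carbon C9 (shared by the tetrahydrofuran ring C and the γ-lactone ring D) as a masked ketone that sits next to the exo CH2 arm (C10) on the quaternary cyclobutane carbon C6. A temporary acyloxy group on C10 ties (R)-2-methylbut-3-enoic acid to a 1-ethoxyvinyl carbinol, and enol ether–olefin ring-closing metathesis closes a six-membered lactone by joining C9 to C11, the lactone CH2. Enol ether hydrolysis and SmI2 excision of the tether oxygen then unveil the 4-oxo acid, which folds with the endo CH2OH into rings C and D. The bicyclo[3.1.1]heptane comes from (R)-carvone by a radical 4-exo epoxide–enone cyclization.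

Key step: step 9

Locants used throughout: C1–C7 of the bicyclo[3.1.1]heptane as in pinane (C1 and C5 bridgeheads, C2–C3–C4 the three-carbon bridge, C6 the quaternary bridge, C7 the CH2 bridge). The arm on C6 that lies over the C2–C4 bridge is called endo (it becomes C8, the OCH2 of ring C); the arm on the C7 side is called exo (it becomes C10). C9 is the spiroketal carbon, C11 the lactone CH2, C12 the methyl-bearing lactone carbon, C13 the lactone carbonyl.

Assumption: (R)-2-methylbut-3-enoic acid is taken as a catalogue building block (otherwise it is reached by classical resolution of the racemic acid).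

Assumption: the two faces of ring C are almost equivalent with respect to the bicycle, so C9 cannot be set by the core; it is set relative to the C12 methyl group under equilibrating acid, and the C9 epimer is returned to the same conditions.

Step 1
Reactants: 1 (R)-(−)-carvone
Product: 2 10-chlorocarvone
Conditions: Ca(OCl)2, CO2 (solid), CH2Cl2/H2O, 0 °C
Reagents that add atoms: calcium hypochlorite, [Ca+2].[O-]Cl.[O-]Cl
Why: Ene-type allylic chlorination by HOCl made in the flask should occur only at the electron-rich isopropenyl group with transposition of its double bond, leaving the conjugated enone and the C5 stereocenter untouched.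

Step 2
Reactants: 2 10-chlorocarvone
Product: 3 allylic pivalate of 10-hydroxycarvone
Conditions: sodium pivalate, NaI (cat.), DMF, 50 °C
Reagents that add atoms: sodium pivalate, CC(C)(C)C(=O)[O-].[Na+]
Why: SN2 displacement of the primary allylic chloride by carboxylate (the SN2' path gives the same product by symmetry) should install the robust ester oxygen that later becomes the oxygen of ring C.

Step 3
Reactants: 3 allylic pivalate
Product: 4 epoxide (both oxirane epimers)
Conditions: mCPBA, CH2Cl2, 0 °C → rt
Reagents that add atoms: m-chloroperoxybenzoic acid, O=C(OO)c1cccc(Cl)c1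
Why: Prilezhaev epoxidation should take the isolated 1,1-disubstituted alkene and not the electron-poor enone, and the new oxirane stereocenter is irrelevant because it becomes a planar radical in step 4.

Step 4
Reactants: 4 epoxide
Product: 5 bicyclic hydroxy ketone (exo CH2OH, endo CH2OPiv)
Conditions: Cp2TiCl2 (2.2 equiv), Zn dust, THF, rt, slow addition of 4; then 1 M HCl
Reagents that add atoms: none
Why: Nugent–RajanBabu homolytic epoxide opening by Cp2TiCl (trivalent titanium) should give the tertiary β-titanoxy radical, which closes the cyclobutane by 4-exo-trig addition to the enone β-carbon (pulled forward by reduction of the α-keto radical to a titanium enolate), the bridgeheads being fixed by the C5 center of carvone and the obligatory cis bridging, while the bulky CH2OTiCp2Cl arm should take the exo position on C6.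

Step 5
Reactants: 5 bicyclic hydroxy ketone
Product: 6 dioxolane alcohol
Conditions: 1,2-bis(trimethylsilyloxy)ethane, TMSOTf (cat.), CH2Cl2, −78 → −20 °C; pyridine quench, aqueous work-up
Reagents that add atoms: 1,2-bis(trimethylsilyloxy)ethane, C[Si](C)(C)OCCO[Si](C)(C)C
Why: Noyori ketalization at low temperature should mask the hindered C3 ketone against the organolithium of step 7 without the acid-promoted 1,3-pivaloyl shift between the two C6 arms that hot protic acid could cause.

Step 6
Reactants: 6 dioxolane alcohol
Product: 7 dioxolane aldehyde
Conditions: Dess–Martin periodinane, pyridine, CH2Cl2, 0 °C → rt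
Reagents that add atoms: none
Why: Dess–Martin oxidation of the neopentylic exo CH2OH should stop at the non-enolizable aldehyde, the pyridine buffer sparing the dioxolane.

Step 7
Reactants: 7 dioxolane aldehyde
Product: 8 1-ethoxyvinyl carbinol (both C10 epimers)
Conditions: ethyl vinyl ether, t-BuLi, THF, −78 → 0 °C; then 7, −78 °C; NH4Cl (aq)
Reagents that add atoms: ethyl vinyl ether, C=COCC
Why: 1,2-Addition of the acyl-anion equivalent 1-ethoxyvinyllithium to the aldehyde at −78 °C should outpace attack on the hindered pivalate, and the new C10 carbinol center may form as a mixture because this oxygen is excised in step 10.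

Step 8
Reactants: 8 1-ethoxyvinyl carbinol; 9 (R)-2-methylbut-3-enoic acid
Product: 10 diene ester (C10 ester of 8 with 9)
Conditions: DCC, DMAP (10 mol%), CH2Cl2, −20 → 0 °C
Reagents that add atoms: none
Why: Steglich esterification at low temperature with substoichiometric DMAP should acylate the hindered carbinol while keeping the activated β,γ-unsaturated acid away from base long enough that its C12 center is carried over unchanged, the non-acidic medium sparing the enol ether.

Step 9
Reactants: 10 diene ester
Product: 11 tether lactone (cyclic enol ether with the C9=C11 double bond)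
Conditions: second-generation Hoveyda–Grubbs catalyst RuCl2(H2IMes)(=CH–C6H4-2-OiPr) (10 mol%), 1,4-benzoquinone (20 mol%), toluene (0.005 M), 80 °C, argon sparge
Reagents that add atoms: none
Why: The ruthenium alkylidene should load onto the unhindered vinyl group of the 2-methylbut-3-enoate, engage the tethered 1,1-disubstituted enol ether in a [2+2] cycloaddition, and release Ru=CH2 (ethylene after turnover) on cycloreversion, which forms the C9=C11 double bond. This is enol ether–olefin ring-closing metathesis, a known route to cyclic enol ethers, and the ring closed is the six-membered lactone C10–O–C13–C12–C11=C9 held together by the temporary C10 acyloxy tether. No stereocenter is created: the C12 methyl center is a spectator and the C10 carbinol center is erased later. The step needs initiation at the vinyl group, because loading on the enol ether would give an unreactive alkoxycarbene; the geminal substitution of the enol ether and its shielding by the quaternary C6 secure this, and the substrate carries no other alkene. Migration of the new double bond into conjugation, which would erode the C12 center, is held back by benzoquinone and by removal of ethylene.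

Step 10
Reactants: 11 tether lactone
Product: 13 keto acid (exo arm CH2–CO–CH2–CH(CH3)–CO2H with C12 R), via oxanedione 12 (not isolated)
Conditions: oxalic acid (cat.), THF/H2O, 0 °C; then crude, SmI2 (2.5 equiv), THF/MeOH, −78 °C; pH 4 phosphate work-up
Reagents that add atoms: water, O
Why: Mild aqueous acid should hydrolyse the cyclic enol ether (C11 protonation, oxocarbenium ion at C9) to the C9 ketone, whose α-acyloxy C10–O bond is then cleaved by SmI2 through ketyl formation and β-elimination of the carboxylate, a standard reductive cleavage of α-heterosubstituted ketones that turns C10 into CH2, frees the C13 acid and leaves the C12 center untouched.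

Step 11
Reactants: 13 keto acid
Product: 15 spiroketal lactone ketone, via hydroxy keto acid 14 (not isolated)
Conditions: NaOMe, MeOH, 50 °C; then 2 M HCl, THF, 40 °C
Reagents that add atoms: water, O
Why: Methoxide transesterification should remove the pivalate and aqueous acid then cleaves the dioxolane and lets the hydroxy keto acid close rings C and D on C9 (thermodynamic spiroketalization), the spiro center settling, with C12 fixed as R, mainly in the arrangement that keeps the C12 methyl group and C10 both pseudo-equatorial (cis) on the lactone envelope and O8 pseudo-axial (anomeric effect).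

Step 12
Reactants: 15 spiroketal lactone ketone
Product: 16 C2=C3 enol triflate
Conditions: Tf2O, 2,6-di-tert-butyl-4-methylpyridine, CH2Cl2, 0 °C → rt
Reagents that add atoms: trifluoromethanesulfonic anhydride, O=S(=O)(OS(=O)(=O)C(F)(F)F)C(F)(F)F
Why: O-Triflation of the ketone with Tf2O and a hindered pyridine base (vinyl triflate synthesis) should favour the more substituted C2=C3 enol triflate, the buffered medium sparing the spiroketal lactone and any C3=C4 isomer being removed by chromatography.

Step 13
Reactants: 16 enol triflate
Product: 17 trisubstituted alkene (α-pinene-type C2=C3)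
Conditions: Pd(OAc)2 (5 mol%), PPh3, Bu3N, HCO2H, DMF, 60 °C
Reagents that add atoms: none
Why: Palladium-catalysed formate reduction of the vinyl triflate (oxidative addition to zerovalent palladium, formate-to-hydride exchange, reductive elimination) should give the alkene without touching the lactone.

Step 14
Reactants: 17 trisubstituted alkene
Product: 19 trans allylic alcohol with exocyclic methylene, via allylic hydroperoxide 18 (not isolated)
Conditions: O2, tetraphenylporphyrin (cat.), visible light, CH2Cl2, 0 °C; then PPh3
Reagents that add atoms: dioxygen, O=O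
Why: The Schenck ene reaction of singlet oxygen should add oxygen to C3 on the face anti to the C6 bridge (the endo C8 arm shields the other face) with abstraction of a methyl hydrogen, as known for α-pinene, and PPh3 reduction of the hydroperoxide then gives the trans allylic alcohol, which sets the C3 center.

Step 15
Reactants: 20 methyl 2,2-dimethyl-3-oxobutanoate
Product: 21 methyl (3S)-3-hydroxy-2,2-dimethylbutanoate
Conditions: H2 (50 atm), RuCl2[(S)-BINAP] (1 mol%), MeOH, 50 °C
Reagents that add atoms: none
Why: Noyori asymmetric hydrogenation of the β-keto ester through the chelated ruthenium hydride should set the carbinol center as S under control of the (S)-BINAP ligand.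

Step 16
Reactants: 21 methyl (3S)-3-hydroxy-2,2-dimethylbutanoate
Product: 22 (3S)-3-hydroxy-2,2-dimethylbutanoic acid
Conditions: LiOH, THF/MeOH/H2O, 40 °C; then 1 M HCl
Reagents that add atoms: lithium hydroxide, [Li+].[OH-]
Why: Saponification of the hindered methyl ester should give the acid without touching the carbinol center, the moderate temperature avoiding retro-aldol cleavage.

Step 17
Reactants: 22 (3S)-3-hydroxy-2,2-dimethylbutanoic acid
Product: 24 (3S)-2,2-dimethyl-3-(triethylsilyloxy)butanoic acid, via bis-silyl derivative 23 (not isolated)
Conditions: Et3SiCl, imidazole, DMF, rt; then AcOH/THF/H2O, 0 °C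
Reagents that add atoms: chlorotriethylsilane, CC[Si](Cl)(CC)CC
Why: Silylation of both hydroxyl and carboxyl groups followed by selective hydrolysis of the labile silyl ester should leave the secondary silyl ether that protects the hydroxyl during acylation.

Step 18
Reactants: 24 (3S)-2,2-dimethyl-3-(triethylsilyloxy)butanoic acid; 19 trans allylic alcohol
Product: 26 silyl-protected ester, via mixed anhydride 25 (not isolated)
Conditions: 2,4,6-trichlorobenzoyl chloride, Et3N, THF, rt; then 19, DMAP, toluene, rt → 40 °C
Reagents that add atoms: none
Why: Yamaguchi esterification through the mixed anhydride and DMAP should acylate the hindered allylic alcohol with the α-quaternary acid with retention at C3, under conditions mild enough to leave the lactone α-center and the spiroketal alone.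

Step 19
Reactants: 26 silyl-protected ester
Product: 27 CNP0212779.5
Conditions: HF·pyridine, pyridine, THF, 0 °C → rt
Reagents that add atoms: none
Why: Fluoride cleavage of the triethylsilyl ether under buffered conditions should release the side-chain hydroxyl without acyl migration, ester cleavage or opening of the spiroketal lactone.

Compound list
1 | (R)-(−)-carvone, (5R)-2-methyl-5-(prop-1-en-2-yl)cyclohex-2-en-1-one | C=C(C)[C@@H]1CC=C(C)C(=O)C1 | starting material
2 | 10-chlorocarvone, (5R)-5-(3-chloroprop-1-en-2-yl)-2-methylcyclohex-2-en-1-one | C=C(CCl)[C@@H]1CC=C(C)C(=O)C1 | intermediate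
3 | 2-[(1R)-4-methyl-5-oxocyclohex-3-en-1-yl]prop-2-en-1-yl 2,2-dimethylpropanoate | C=C(COC(=O)C(C)(C)C)[C@@H]1CC=C(C)C(=O)C1 | intermediate
4 | {2-[(1R)-4-methyl-5-oxocyclohex-3-en-1-yl]oxiran-2-yl}methyl 2,2-dimethylpropanoate, both oxirane epimers | CC(C)(C)C(=O)OCC1(CO1)[C@@H]1CC=C(C)C(=O)C1 | intermediate
5 | 2-methylbicyclo[3.1.1]heptan-3-one with C6 carrying an exo CH2OH and an endo CH2O-pivaloyl arm; bridgeheads as in (−)-β-pinene; C2 epimers | CC1C(=O)C[C@H]2C[C@@H]1[C@@]2(CO)COC(=O)C(C)(C)C | intermediate
6 | 3,3-ethylenedioxy ketal (dioxolane) of 5 | CC1C2(OCCO2)C[C@H]3C[C@@H]1[C@@]3(CO)COC(=O)C(C)(C)C | intermediate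
7 | dioxolane aldehyde: exo arm of 6 oxidised to CHO | CC1C2(OCCO2)C[C@H]3C[C@@H]1[C@@]3(C=O)COC(=O)C(C)(C)C | intermediate
8 | carbinol with exo arm CH(OH)–C(OEt)=CH2, both C10 epimers | CC1C2(OCCO2)C[C@H]3C[C@@H]1[C@@]3(C(O)C(=C)OCC)COC(=O)C(C)(C)C | intermediate
9 | (R)-2-methylbut-3-enoic acid | C=C[C@@H](C)C(=O)O | starting material
10 | diene ester: 8 acylated on the C10 oxygen with the (R)-2-methylbut-3-enoyl group | CC1C2(OCCO2)C[C@H]3C[C@@H]1[C@@]3(C(OC(=O)[C@H](C)C=C)C(=C)OCC)COC(=O)C(C)(C)C | intermediate
11 | tether lactone: (3R)-5-ethoxy-3-methyl-3,6-dihydro-2H-pyran-2-one whose ring C6 (= C10) is bonded to C6 of the ketal-protected bicycle, endo CH2OPiv retained | CC1C2(OCCO2)C[C@H]3C[C@@H]1[C@@]3(C1OC(=O)[C@H](C)C=C1OCC)COC(=O)C(C)(C)C | intermediate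
12 | (3R)-3-methyloxane-2,5-dione analogue of 11 (C9 ketone) | CC1C2(OCCO2)C[C@H]3C[C@@H]1[C@@]3(C1OC(=O)[C@H](C)CC1=O)COC(=O)C(C)(C)C | intermediate (not isolated)
13 | keto acid: exo arm CH2–CO–CH2–CH(CH3)–CO2H with C12 R; endo CH2OPiv; C3 dioxolane | CC1C2(OCCO2)C[C@H]3C[C@@H]1[C@@]3(CC(=O)C[C@@H](C)C(=O)O)COC(=O)C(C)(C)C | intermediate
14 | hydroxy keto acid: 13 with the endo arm as CH2OH | CC1C2(OCCO2)C[C@H]3C[C@@H]1[C@@]3(CC(=O)C[C@@H](C)C(=O)O)CO | intermediate (not isolated)
15 | spiroketal lactone ketone: C6 of 2-methylbicyclo[3.1.1]heptan-3-one is C3 of an oxolane (O on the endo CH2) whose C5 (= C9, R) is the spiro carbon of a (3R)-3-methyl-γ-butyrolactone | CC1C(=O)C[C@H]2C[C@@H]1[C@@]21CO[C@@]2(C[C@@H](C)C(=O)O2)C1 | intermediate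
16 | C2=C3 enol triflate of 15 | CC1=C(OS(=O)(=O)C(F)(F)F)C[C@H]2C[C@@H]1[C@@]21CO[C@@]2(C[C@@H](C)C(=O)O2)C1 | intermediate
17 | 2-methylbicyclo[3.1.1]hept-2-ene analogue of 15 (α-pinene-type alkene) | CC1=CC[C@H]2C[C@@H]1[C@@]21CO[C@@]2(C[C@@H](C)C(=O)O2)C1 | intermediate
18 | allylic hydroperoxide: 2-methylene, C3–OOH anti to the C6 bridge | C=C1[C@@H](OO)C[C@H]2C[C@@H]1[C@@]21CO[C@@]2(C[C@@H](C)C(=O)O2)C1 | intermediate (not isolated)
19 | trans allylic alcohol: 2-methylene, C3–OH anti to the C6 bridge (C3 S) | C=C1[C@@H](O)C[C@H]2C[C@@H]1[C@@]21CO[C@@]2(C[C@@H](C)C(=O)O2)C1 | intermediate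
20 | methyl 2,2-dimethyl-3-oxobutanoate | COC(=O)C(C)(C)C(C)=O | starting material
21 | methyl (3S)-3-hydroxy-2,2-dimethylbutanoate | COC(=O)C(C)(C)[C@H](C)O | intermediate
22 | (3S)-3-hydroxy-2,2-dimethylbutanoic acid | OC(=O)C(C)(C)[C@H](C)O | intermediate
23 | triethylsilyl (3S)-2,2-dimethyl-3-(triethylsilyloxy)butanoate | CC[Si](CC)(CC)OC(=O)C(C)(C)[C@H](C)O[Si](CC)(CC)CC | intermediate (not isolated)
24 | (3S)-2,2-dimethyl-3-(triethylsilyloxy)butanoic acid | OC(=O)C(C)(C)[C@H](C)O[Si](CC)(CC)CC | intermediate
25 | mixed anhydride of 24 with 2,4,6-trichlorobenzoic acid | O=C(OC(=O)C(C)(C)[C@H](C)O[Si](CC)(CC)CC)c1c(Cl)cc(Cl)cc1Cl | intermediate (not isolated)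
26 | C3 ester of 19 with 24 (triethylsilyl ether of the target) | C=C1[C@@H](OC(=O)C(C)(C)[C@H](C)O[Si](CC)(CC)CC)C[C@H]2C[C@@H]1[C@@]21CO[C@@]2(C[C@@H](C)C(=O)O2)C1 | intermediate
27 | CNP0212779.5: C3 (3S)-3-hydroxy-2,2-dimethylbutanoate of 19; in the locants used here C1 R, C3 S, C5 R, C6 S, C9 R, C12 R | C=C1[C@@H](OC(=O)C(C)(C)[C@H](C)O)C[C@H]2C[C@@H]1[C@@]21CO[C@@]2(C[C@@H](C)C(=O)O2)C1 | target

Total step count: 19 (16 in the main line, 3 for the side-chain acid). Longest linear sequence: 16 steps (steps 1–14, 18 and 19).

Steps most likely to fail

Step 4. The 4-exo closure may give poor control over which hydroxymethyl arm of C6 ends exo, so that the C6 configuration is lost. The fallback sets out from 5 (as the C6-epimer mixture) and comes back at 7. Methanolysis of the pivalate (NaOMe, MeOH) gives the keto diol F1, in which C6 is no longer stereogenic, so both epimers converge. Ketalization as in step 5 gives the dioxolane diol F2. Oxoammonium oxidation (TEMPO, PhI(OAc)2, CH2Cl2) should take the less hindered exo CH2OH, the endo arm being screened by the dioxolane, to give the hydroxy aldehyde F3. Pivaloylation (PivCl, pyridine) then gives 7. Stereocontrol at C6 thus comes from steric differentiation of the two arms instead of from the radical closure.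

Step 9. The catalyst may be arrested by loading onto the enol ether (unreactive alkoxycarbene), or the double bond may migrate and erode the C12 center. The fallback sets out from 8 and comes back at 13. The carbinol epimers of 8 are separated and acylated with propanoyl chloride (pyridine, DMAP) to the propanoate F4. Ireland–Claisen rearrangement (lithium diisopropylamide, TMSCl, THF or THF/DMPU, −78 °C → rt) follows, with the ketene acetal geometry chosen for each epimer so that the chair transition state transfers the C10 configuration to C12 as R. Aqueous work-up gives the enol ether acid F5. Oxalic acid in wet THF then hydrolyses the enol ether to 13. In this variant the C10 oxygen leaves in the sigmatropic step and neither the sensitive acid 9 nor SmI2 is needed.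

Step 11. The thermodynamic bias at the spiro carbon C9 may be low, so that equilibration leaves much of the C9 epimer. The fallback sets out from 13 and comes back at 15. NaBH4 reduction of the C9 ketone and acid-induced lactonization give the γ-lactone F6 (both C9 epimers serve). NaOMe in MeOH, then aqueous HCl, remove the pivalate and the dioxolane and re-close the lactone to the hydroxy keto lactone F7. Hypoiodite oxidation (PhI(OAc)2, I2, visible light, cyclohexane/CH2Cl2) generates the C8 alkoxy radical; 1,5-hydrogen transfer from C9 and oxidation give the lactone oxocarbenium ion. The hydroxyl should trap this ion under kinetic control on the face anti to the C12 methyl group (inside attack on the five-membered cation), giving 15 without acid equilibration.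

Further compounds
F1 | step 4 | keto diol: 6,6-bis(hydroxymethyl)-2-methylbicyclo[3.1.1]heptan-3-one, bridgeheads as in 5 | CC1C(=O)C[C@H]2C[C@@H]1C2(CO)CO
F2 | step 4 | dioxolane of F1 | CC1C2(OCCO2)C[C@H]3C[C@@H]1C3(CO)CO
F3 | step 4 | hydroxy aldehyde: exo CHO, endo CH2OH, C3 dioxolane | CC1C2(OCCO2)C[C@H]3C[C@@H]1[C@@]3(C=O)CO
F4 | step 9 | propanoate of 8 on the C10 oxygen | CC1C2(OCCO2)C[C@H]3C[C@@H]1[C@@]3(C(OC(=O)CC)C(=C)OCC)COC(=O)C(C)(C)C
F5 | step 9 | enol ether acid: exo arm CH=C(OEt)–CH2–CH(CH3)–CO2H with C12 R | CC1C2(OCCO2)C[C@H]3C[C@@H]1[C@@]3(C=C(OCC)C[C@@H](C)C(=O)O)COC(=O)C(C)(C)C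
F6 | step 11 | γ-lactone: exo arm CH2 bonded to C5 of a (3R)-3-methyloxolan-2-one, both C9 epimers; endo CH2OPiv; C3 dioxolane | CC1C2(OCCO2)C[C@H]3C[C@@H]1[C@@]3(CC1C[C@@H](C)C(=O)O1)COC(=O)C(C)(C)C
F7 | step 11 | hydroxy keto lactone: F6 with free endo CH2OH and free C3 ketone | CC1C(=O)C[C@H]2C[C@@H]1[C@@]2(CC1C[C@@H](C)C(=O)O1)CO
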